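The tetrahydrofuran (ring A) is numbered O1, C2 (trimethoxyphenyl), C3 (bearing hydroxymethyl C6), C4 (bearing carbonyl C7), C5. Because the C3 and C4 substituents are cis, the C6 oxygen and C7 can be tied into a temporary cis-fused ring B, giving a 2,6-diaryl-3,7-dioxabicyclo[3.3.0]octane. One operation builds this bicycle from an acyclic epoxy cinnamyl ether: titanocene-induced epoxide opening gives a C4 radical that closes onto C3, and iodine then lets the former epoxide oxygen O1 capture benzylic C2. The carbinol stereocentre of the precursor, secured by Sharpless kinetic resolution, directs all three ring-A stereocentres and is finally erased by benzylic oxidation, which opens ring B to ketone and alcohol.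

Key step: step 5

Remark: the three starting materials are taken as commercially available.

Step 1
Reactants: 1 3,4-dimethoxybenzaldehyde; 2 vinylmagnesium bromide
Product: 3 rac-1-(3,4-dimethoxyphenyl)prop-2-en-1-ol
Conditions: THF, −20 to 0 °C; aq. NH4Cl
Reagents that add atoms: none
Why: Grignard 1,2-addition of the vinyl nucleophile to the aryl aldehyde should give the racemic allylic alcohol, which needs no stereocontrol because step 2 resolves it.

Step 2
Reactants: 3 rac-1-(3,4-dimethoxyphenyl)prop-2-en-1-ol
Product: 4 (R)-(3,4-dimethoxyphenyl)[(2S)-oxiran-2-yl]methanol (anti epoxy alcohol)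
Conditions: Ti(OiPr)4 (10 mol %), D-(−)-diisopropyl tartrate (15 mol %), t-BuOOH (0.45 equiv), 4 Å MS, CH2Cl2, −20 °C
Reagents that add atoms: tert-butyl hydroperoxide, CC(C)(C)OO
Why: Sharpless kinetic resolution by asymmetric epoxidation: the titanium tartrate catalyst made from D-(−)-DIPT should epoxidize the (S)-enantiomer of 3 much faster than the (R)-enantiomer and from the face that gives the anti (erythro) epoxy alcohol, so that stopping below half conversion leaves the (R)-alcohol untouched (removed by chromatography) and gives 4 with the carbinol configuration required later (its descriptor reads R in 4 only because the oxirane carbon now outranks the aryl group).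

Step 3
Reactants: 5 (E)-3-(3,4,5-trimethoxyphenyl)prop-2-en-1-ol
Product: 6 (E)-5-(3-bromoprop-1-en-1-yl)-1,2,3-trimethoxybenzene
Conditions: PBr3 (0.4 equiv), Et2O, 0 °C; used crude at once
Reagents that add atoms: phosphorus tribromide, BrP(Br)Br
Why: Bromination of a primary allylic alcohol with PBr3 (SN2 on the phosphite ester) should give the cinnamyl bromide with retained E geometry.

Step 4
Reactants: 4 (R)-(3,4-dimethoxyphenyl)[(2S)-oxiran-2-yl]methanol; 6 (E)-5-(3-bromoprop-1-en-1-yl)-1,2,3-trimethoxybenzene
Product: 7 (2S)-2-[(R)-(3,4-dimethoxyphenyl){[(2E)-3-(3,4,5-trimethoxyphenyl)prop-2-en-1-yl]oxy}methyl]oxirane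
Conditions: NaH, n-Bu4NI (cat.), THF–DMF, 0 °C to rt
Reagents that add atoms: none
Why: Williamson ether synthesis: the sodium alkoxide of 4 should displace the primary allylic bromide by SN2 faster than it undergoes Payne rearrangement under cold aprotic conditions, and no stereocentre is touched.

Step 5
Reactants: 7 (2S)-2-[(R)-(3,4-dimethoxyphenyl){[(2E)-3-(3,4,5-trimethoxyphenyl)prop-2-en-1-yl]oxy}methyl]oxirane
Product: 9 (1S,3aR,4S,6aR)-1-(3,4-dimethoxyphenyl)-4-(3,4,5-trimethoxyphenyl)tetrahydro-1H,3H-furo[3,4-c]furan, via benzylic iodide 8 (not isolated)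
Conditions: Cp2TiCl2 (2.5 equiv), Zn dust, THF, rt (forms Cp2TiCl, trivalent titanium); 7 added slowly at high dilution; then I2 (1.3 equiv), rt to 55 °C
Reagents that add atoms: none
Why: Cp2TiCl transfers one electron to the oxirane, which opens to the secondary C4 radical with O1 held on tetravalent titanium; this radical adds 5-exo-trig to C3 of the cinnamyl double bond (bond C3–C4, ring B), the benzylic C2 radical is trapped by a second Cp2TiCl, and iodine converts the benzylic titanium species into iodide 8, which the titanium alkoxide O1 displaces in an SN1-like 5-exo-tet closure (bond O1–C2, ring A). The closest known reaction type is the titanocene chloride mediated radical cyclization of epoxy allyl ethers with iodine quench, used to make 2,6-diaryl furofurans. C3 and C4 should come out cis because two fused five-membered rings tolerate only a cis junction, and the aryl group on C7 should take the position trans to the C4 side chain in the chair-like transition state of the 5-exo closure, so the (R)-carbinol centre of 7 fixes the absolute configuration of C3 and C4. C2 is set in the capture of the trimethoxybenzyl cation, where both epimers of 8 should converge on the aryl-exo product. The step needs opening to the C4 and not the C5 radical (the more substituted radical is favoured), ring closure faster than reduction of the C4 radical (fast attack on a styrene-type acceptor under dilution) and attack at C3 and not C2 (only C3 gives a five-membered ring and a benzylic radical). The minor diastereomer has to be removed at this stage, because after step 6 it would become the enantiomer of the target.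

Step 6
Reactants: 9 (1S,3aR,4S,6aR)-1-(3,4-dimethoxyphenyl)-4-(3,4,5-trimethoxyphenyl)tetrahydro-1H,3H-furo[3,4-c]furan
Product: 10 Magnone B, (2S,3R,4R)-4-(3,4-dimethoxybenzoyl)-3-(hydroxymethyl)-2-(3,4,5-trimethoxyphenyl)tetrahydrofuran
Conditions: DDQ (1.2 equiv), CH2Cl2–pH 7 phosphate buffer (10:1), 0 °C
Reagents that add atoms: water, O
Why: DDQ oxidation of a benzylic ether: hydride abstraction should occur at C7–H, where the oxocarbenium ion is stabilized by the conjugated para-methoxy group of the 3,4-dimethoxyphenyl ring (the 4-methoxy group of the trimethoxyphenyl ring at C2 is twisted out of conjugation), water adds, and the hemiketal opens to the aryl ketone and the C6 alcohol, leaving C2, C3 and C4 untouched so that the cis relation of C3 and C4 set by the ring fusion is kept under cold buffered conditions.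

Compound list
1 | 3,4-dimethoxybenzaldehyde | COc1ccc(C=O)cc1OC | starting material
2 | vinylmagnesium bromide | C=C[Mg]Br | starting material
3 | rac-1-(3,4-dimethoxyphenyl)prop-2-en-1-ol | COc1ccc(C(O)C=C)cc1OC | intermediate
4 | (R)-(3,4-dimethoxyphenyl)[(2S)-oxiran-2-yl]methanol | COc1ccc([C@@H](O)[C@@H]2CO2)cc1OC | intermediate
5 | (E)-3-(3,4,5-trimethoxyphenyl)prop-2-en-1-ol | COc1cc(/C=C/CO)cc(OC)c1OC | starting material
6 | (E)-5-(3-bromoprop-1-en-1-yl)-1,2,3-trimethoxybenzene | COc1cc(/C=C/CBr)cc(OC)c1OC | intermediate
7 | (2S)-2-[(R)-(3,4-dimethoxyphenyl){[(2E)-3-(3,4,5-trimethoxyphenyl)prop-2-en-1-yl]oxy}methyl]oxirane | COc1ccc([C@@H](OC/C=C/c2cc(OC)c(OC)c(OC)c2)[C@@H]3CO3)cc1OC | intermediate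
8 | chlorotitanocene alkoxide of [(2S,3R,4R)-2-(3,4-dimethoxyphenyl)-4-[iodo(3,4,5-trimethoxyphenyl)methyl]tetrahydrofuran-3-yl]methanol (benzylic iodide, both epimers at the iodide carbon) | COc1ccc([C@H]2OC[C@H](C(I)c3cc(OC)c(OC)c(OC)c3)[C@@H]2C[O-])cc1OC.[Ti+4].[Cl-].c1cc[cH-]c1.c1cc[cH-]c1 | intermediate
9 | (1S,3aR,4S,6aR)-1-(3,4-dimethoxyphenyl)-4-(3,4,5-trimethoxyphenyl)tetrahydro-1H,3H-furo[3,4-c]furan | COc1ccc([C@@H]3[C@H]2CO[C@H](c4cc(OC)c(OC)c(OC)c4)[C@H]2CO3)cc1OC | intermediate
10 | Magnone B, (2S,3R,4R)-4-(3,4-dimethoxybenzoyl)-3-(hydroxymethyl)-2-(3,4,5-trimethoxyphenyl)tetrahydrofuran | COc1ccc(C(=O)[C@H]2CO[C@H](c3cc(OC)c(OC)c(OC)c3)[C@H]2CO)cc1OC | target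

Total step count: 6
Longest linear sequence: 5 steps (steps 1, 2, 4, 5, 6)

Steps most likely to fail

Step 6. Hydride abstraction may also take place at the other benzylic ether carbon (C2), the product may be oxidized further, or the freed ketone may epimerize at C4 under the acidic hydroquinone. The fallback sets out from 9 and comes back at 10, replacing C–H oxidation by ionization. Treatment of 9 with Ac2O and catalytic Sc(OTf)3 at low temperature should ionize the more labile C7–O bond next to the dimethoxyphenyl ring and acetylate the ring-B oxygen, giving [(2S,3R,4R)-4-[acetoxy(3,4-dimethoxyphenyl)methyl]-2-(3,4,5-trimethoxyphenyl)tetrahydrofuran-3-yl]methyl acetate F1. Methanolysis (K2CO3, MeOH) should give [(2S,3R,4R)-4-[hydroxy(3,4-dimethoxyphenyl)methyl]-2-(3,4,5-trimethoxyphenyl)tetrahydrofuran-3-yl]methanol F2. MnO2 in CH2Cl2 should then oxidize only the benzylic secondary alcohol, so that 10 forms under neutral conditions and C4 becomes enolizable only in the last operation.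

Step 5. The first radical may be reduced by a second titanocene chloride with loss of the β-alkoxy group before it cyclizes, the benzylic end of the cascade may be reduced or eliminate instead of being captured by O1, or the 5-exo closure may show poor facial control. The fallback sets out from 4 and comes back at 9, forming the two bonds in separate flasks with an alkyne as radical acceptor. O-Propargylation of 4 (NaH, propargyl bromide, THF) should give (2S)-2-[(R)-(3,4-dimethoxyphenyl)(prop-2-yn-1-yloxy)methyl]oxirane F3. Sonogashira coupling with 5-iodo-1,2,3-trimethoxybenzene (Pd(PPh3)2Cl2, CuI, Et3N) should give (2S)-2-[(R)-(3,4-dimethoxyphenyl){[3-(3,4,5-trimethoxyphenyl)prop-2-yn-1-yl]oxy}methyl]oxirane F4. Cp2TiCl (from Cp2TiCl2 and Zn, THF, acidic work-up) should open the epoxide and close 5-exo-dig to [(2S,3R)-2-(3,4-dimethoxyphenyl)-4-(3,4,5-trimethoxybenzylidene)tetrahydrofuran-3-yl]methanol F5. Catalytic camphorsulfonic acid in CH2Cl2 should protonate the styrene double bond at C3 and let the primary alcohol capture the trimethoxybenzyl cation, reversibly, so that the cis-fused aryl-exo bicycle 9 accumulates.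

Step 2. The Lewis-acidic titanium alkoxide may ionize the electron-rich benzylic alcohol or open the terminal epoxide of the product with isopropoxide, and the rate difference between the enantiomers may be too small. The fallback sets out from 3 and comes back at 4, separating resolution from epoxidation. Candida antarctica lipase B with vinyl acetate in hexane should acylate the (R)-alcohol, following the usual enantiopreference of this lipase, to (R)-1-(3,4-dimethoxyphenyl)prop-2-en-1-yl acetate F7 and leave (S)-1-(3,4-dimethoxyphenyl)prop-2-en-1-ol F6. Hydroxyl-directed epoxidation of F6 (VO(acac)2 cat., t-BuOOH, CH2Cl2, 0 °C) should give mainly 4. The minor syn epimer (R)-(3,4-dimethoxyphenyl)[(2R)-oxiran-2-yl]methanol F8 is removed by chromatography, although it would converge in step 5 because the oxirane carbon becomes a planar radical.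

Further compounds
F1 | step 6 | [(2S,3R,4R)-4-[acetoxy(3,4-dimethoxyphenyl)methyl]-2-(3,4,5-trimethoxyphenyl)tetrahydrofuran-3-yl]methyl acetate | COc1ccc(C(OC(C)=O)[C@H]2CO[C@H](c3cc(OC)c(OC)c(OC)c3)[C@H]2COC(C)=O)cc1OC
F2 | step 6 | [(2S,3R,4R)-4-[hydroxy(3,4-dimethoxyphenyl)methyl]-2-(3,4,5-trimethoxyphenyl)tetrahydrofuran-3-yl]methanol | COc1ccc(C(O)[C@H]2CO[C@H](c3cc(OC)c(OC)c(OC)c3)[C@H]2CO)cc1OC
F3 | step 5 | (2S)-2-[(R)-(3,4-dimethoxyphenyl)(prop-2-yn-1-yloxy)methyl]oxirane | COc1ccc([C@@H](OCC#C)[C@@H]2CO2)cc1OC
F4 | step 5 | (2S)-2-[(R)-(3,4-dimethoxyphenyl){[3-(3,4,5-trimethoxyphenyl)prop-2-yn-1-yl]oxy}methyl]oxirane | COc1ccc([C@@H](OCC#Cc2cc(OC)c(OC)c(OC)c2)[C@@H]3CO3)cc1OC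
F5 | step 5 | [(2S,3R)-2-(3,4-dimethoxyphenyl)-4-(3,4,5-trimethoxybenzylidene)tetrahydrofuran-3-yl]methanol | COc1ccc([C@H]2OCC(=Cc3cc(OC)c(OC)c(OC)c3)[C@@H]2CO)cc1OC
F6 | step 2 | (S)-1-(3,4-dimethoxyphenyl)prop-2-en-1-ol | COc1ccc([C@@H](O)C=C)cc1OC
F7 | step 2 | (R)-1-(3,4-dimethoxyphenyl)prop-2-en-1-yl acetate | COc1ccc([C@H](OC(C)=O)C=C)cc1OC
F8 | step 2 | (R)-(3,4-dimethoxyphenyl)[(2R)-oxiran-2-yl]methanol | COc1ccc([C@@H](O)[C@H]2CO2)cc1OC
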